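**Retrosynthetic overview**

1. The strategy rests on ring D, a 2-alkylbenzene-1,4-diol: C1(OH)–C2(CH2CH2–ring C)–C3(H)–C4(OH)–C5(H)–C6(H). A benzannulation builds this from three pieces: C4–C5–C6 from a methoxy(vinyl)carbene ligand, C3–C2 from a terminal alkyne, and C1 from CO. The oxygen at C4 arrives as a methyl ether and the oxygen at C1 as a free phenol.
2. Ring D is therefore disconnected into the 4-arylbut-1-yne carrying rings A, B and C plus pentacarbonyl[methoxy(vinyl)carbene]chromium. Three C–C bonds form: C4–C3, C2–C1 and C1–C6.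
3. The alkyne comes from a ring C benzylic bromide and lithiated 1-(trimethylsilyl)propyne. The A–B ethano bridge comes from a Wittig reaction and hydrogenation. The B–C diaryl ether comes from SNAr of 3-hydroxy-4-methoxybenzyl alcohol on 4-fluorobenzaldehyde.
4. Rings A, B and C are bought as benzene rings. Ring D is the only ring formed, in the penultimate step, and BBr3 then cleaves the three methyl ethers.

Key step: step 8

Remark: the target has no stereocentre; stilbene 6 is carried as an E/Z mixture because both isomers give the same bibenzyl in step 3.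

**Route**

Step 1
Reactants: 1 3-hydroxy-4-methoxybenzyl alcohol; 2 4-fluorobenzaldehyde
Product: 3 4-[5-(hydroxymethyl)-2-methoxyphenoxy]benzaldehyde
Conditions: K2CO3, DMF, 120 °C
Reagents that add atoms: none
Why: SNAr through a Meisenheimer intermediate: the phenoxide of 1 (the aliphatic OH is not deprotonated by K2CO3) displaces the fluoride that the para formyl group activates.

Step 2
Reactants: 3 4-[5-(hydroxymethyl)-2-methoxyphenoxy]benzaldehyde; 4 (3-methoxybenzyl)triphenylphosphonium chloride
Product: 6 (4-methoxy-3-{4-[2-(3-methoxyphenyl)ethenyl]phenoxy}phenyl)methanol (E/Z mixture), via phosphonium ylide 5 (not isolated)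
Conditions: 4, KOtBu, THF, 0 °C; then 3, 0 °C to rt
Reagents that add atoms: none
Why: Wittig olefination with a semi-stabilised benzylic ylide, which is too weak a base to be quenched by the free CH2OH group; the E/Z ratio does not matter because the double bond is saturated next.

Step 3
Reactants: 6 (4-methoxy-3-{4-[2-(3-methoxyphenyl)ethenyl]phenoxy}phenyl)methanol
Product: 7 (4-methoxy-3-{4-[2-(3-methoxyphenyl)ethyl]phenoxy}phenyl)methanol
Conditions: H2 (1 atm), 10% Pd/C, Ph2S (cat.), EtOAc, rt
Reagents that add atoms: none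
Why: Heterogeneous catalytic hydrogenation of a stilbene; Ph2S tempers the Pd/C so that the electron-rich benzylic C–O bond should not be hydrogenolysed.

Step 4
Reactants: 7 (4-methoxy-3-{4-[2-(3-methoxyphenyl)ethyl]phenoxy}phenyl)methanol
Product: 8 4-(bromomethyl)-1-methoxy-2-{4-[2-(3-methoxyphenyl)ethyl]phenoxy}benzene
Conditions: PBr3, CH2Cl2, 0 °C; used crude
Reagents that add atoms: phosphorus tribromide, BrP(Br)Br
Why: Bromination of a primary benzylic alcohol through its phosphite ester with SN2 displacement by bromide; the aryl ethers are inert at 0 °C.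

Step 5
Reactants: 8 4-(bromomethyl)-1-methoxy-2-{4-[2-(3-methoxyphenyl)ethyl]phenoxy}benzene; 9 1-(trimethylsilyl)propyne
Product: 11 [4-(4-methoxy-3-{4-[2-(3-methoxyphenyl)ethyl]phenoxy}phenyl)but-1-yn-1-yl]trimethylsilane, via 3-lithio-1-(trimethylsilyl)propyne 10 (not isolated)
Conditions: 9, n-BuLi, THF, −78 to −20 °C; then 8, −78 °C to rt
Reagents that add atoms: none
Why: SN2 alkylation of the propargylic anion of a silylpropyne, which reacts with reactive primary halides at its CH2 terminus because the silyl group shields the other end, giving the homopropargyl arene.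

Step 6
Reactants: 11 [4-(4-methoxy-3-{4-[2-(3-methoxyphenyl)ethyl]phenoxy}phenyl)but-1-yn-1-yl]trimethylsilane
Product: 12 4-(but-3-yn-1-yl)-1-methoxy-2-{4-[2-(3-methoxyphenyl)ethyl]phenoxy}benzene
Conditions: K2CO3, MeOH/THF, rt
Reagents that add atoms: none
Why: Methoxide-catalysed protodesilylation of the alkynyl C–Si bond, which leaves every ether untouched.

Step 7
Reactants: 13 chromium hexacarbonyl Cr(CO)6; 14 vinylmagnesium bromide
Product: 16 pentacarbonyl[methoxy(vinyl)carbene]chromium, via bromomagnesium acylchromate 15 (not isolated)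
Conditions: THF, 0 °C to rt; then Me3OBF4, CH2Cl2/H2O, 0 °C; cold pentane/SiO2 filtration, used at once
Reagents that add atoms: trimethyloxonium tetrafluoroborate, C[O+](C)C.F[B-](F)(F)F
Why: Fischer carbene synthesis: the vinyl nucleophile adds to a CO ligand to give acylchromate 15, whose oxygen is methylated by the hard oxonium salt; the polymerisation-prone complex is kept cold and dilute and is not stored.

Step 8
Reactants: 12 4-(but-3-yn-1-yl)-1-methoxy-2-{4-[2-(3-methoxyphenyl)ethyl]phenoxy}benzene; 16 pentacarbonyl[methoxy(vinyl)carbene]chromium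
Product: 18 4-methoxy-2-[2-(4-methoxy-3-{4-[2-(3-methoxyphenyl)ethyl]phenoxy}phenyl)ethyl]phenol, via tricarbonylchromium phenol complex 17 (not isolated)
Conditions: 16 (2.5 equiv, in portions), degassed THF (0.03 M), 50 °C, Ar; then air, Et2O, daylight, rt
Reagents that add atoms: none
Why: Thermal loss of one CO from the zerovalent chromium carbene 16 lets the terminal alkyne of 12 insert into the Cr=C bond, its unsubstituted CH carbon bonding to the carbene carbon, and migratory CO insertion then gives an η4-dienylketene complex. Ring D closes by a thermal six-electron disrotatory electrocyclisation in which the ketene carbon bonds to the CH2 terminus of the former vinyl group, and enolisation of the cyclohexadienone gives the phenol as its Cr(CO)3 complex 17, which air and light strip to 18. The closest known reaction type is the Dötz benzannulation of alkenyl(alkoxy)carbene chromium complexes with terminal alkynes, used here with the unsubstituted vinyl member. No stereocentre is formed. The step needs regioselective insertion so that the chain ends next to the CO-derived phenol carbon, which the size difference between H and the CH2CH2Ar group of a terminal alkyne secures, and it needs annulation to outrun polymerisation of the vinyl complex, which is met by adding fresh 16 in excess and in portions to a dilute solution. Alkenyl complexes in THF favour the phenol over cyclobutenone or indene products, and the aryl methyl ethers and the diaryl ether of 12 take no part.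

Step 9
Reactants: 18 4-methoxy-2-[2-(4-methoxy-3-{4-[2-(3-methoxyphenyl)ethyl]phenoxy}phenyl)ethyl]phenol
Product: 19 2-[2-(4-hydroxy-3-{4-[2-(3-hydroxyphenyl)ethyl]phenoxy}phenyl)ethyl]benzene-1,4-diol
Conditions: BBr3 (excess), CH2Cl2, −78 °C to rt; then H2O, aq. Na2S2O4 wash
Reagents that add atoms: none
Why: BBr3 cleavage of the three aryl methyl ethers (bromide attacks the O-methyl group of the boron-complexed ether) leaves the diaryl ether and both ethano bridges intact, and the reductive wash keeps the hydroquinone from air oxidation.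

**Compound list**

1 | 3-hydroxy-4-methoxybenzyl alcohol | COc1ccc(CO)cc1O | starting material
2 | 4-fluorobenzaldehyde | O=Cc1ccc(F)cc1 | starting material
3 | 4-[5-(hydroxymethyl)-2-methoxyphenoxy]benzaldehyde | O=Cc1ccc(Oc2cc(CO)ccc2OC)cc1 | intermediate
4 | (3-methoxybenzyl)triphenylphosphonium chloride | COc1cccc(C[P+](c2ccccc2)(c2ccccc2)c2ccccc2)c1.[Cl-] | starting material
5 | (3-methoxybenzylidene)triphenylphosphorane (not isolated) | COc1cccc(C=P(c2ccccc2)(c2ccccc2)c2ccccc2)c1 | intermediate
6 | (4-methoxy-3-{4-[2-(3-methoxyphenyl)ethenyl]phenoxy}phenyl)methanol, E/Z mixture | COc1cccc(C=Cc2ccc(Oc3cc(CO)ccc3OC)cc2)c1 | intermediate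
7 | (4-methoxy-3-{4-[2-(3-methoxyphenyl)ethyl]phenoxy}phenyl)methanol | COc1cccc(CCc2ccc(Oc3cc(CO)ccc3OC)cc2)c1 | intermediate
8 | 4-(bromomethyl)-1-methoxy-2-{4-[2-(3-methoxyphenyl)ethyl]phenoxy}benzene | COc1cccc(CCc2ccc(Oc3cc(CBr)ccc3OC)cc2)c1 | intermediate
9 | 1-(trimethylsilyl)propyne | CC#C[Si](C)(C)C | starting material
10 | 3-lithio-1-(trimethylsilyl)propyne (not isolated) | [Li]CC#C[Si](C)(C)C | intermediate
11 | [4-(4-methoxy-3-{4-[2-(3-methoxyphenyl)ethyl]phenoxy}phenyl)but-1-yn-1-yl]trimethylsilane | COc1cccc(CCc2ccc(Oc3cc(CCC#C[Si](C)(C)C)ccc3OC)cc2)c1 | intermediate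
12 | 4-(but-3-yn-1-yl)-1-methoxy-2-{4-[2-(3-methoxyphenyl)ethyl]phenoxy}benzene | C#CCCc1ccc(OC)c(Oc2ccc(CCc3cccc(OC)c3)cc2)c1 | intermediate
13 | chromium hexacarbonyl Cr(CO)6 | O=C=[Cr](=C=O)(=C=O)(=C=O)(=C=O)=C=O | starting material
14 | vinylmagnesium bromide | C=C[Mg]Br | starting material
15 | bromomagnesium pentacarbonyl(acryloyl)chromate (not isolated) | C=CC(O[Mg]Br)=[Cr](=C=O)(=C=O)(=C=O)(=C=O)=C=O | intermediate
16 | pentacarbonyl[methoxy(vinyl)carbene]chromium | COC(C=C)=[Cr](=C=O)(=C=O)(=C=O)(=C=O)=C=O | intermediate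
17 | tricarbonylchromium complex of 18, Cr(CO)3 η6-bound to ring D, written as two components (not isolated) | COc1ccc(O)c(CCc2ccc(OC)c(Oc3ccc(CCc4cccc(OC)c4)cc3)c2)c1.O=C=[Cr](=C=O)=C=O | intermediate
18 | 4-methoxy-2-[2-(4-methoxy-3-{4-[2-(3-methoxyphenyl)ethyl]phenoxy}phenyl)ethyl]phenol | COc1ccc(O)c(CCc2ccc(OC)c(Oc3ccc(CCc4cccc(OC)c4)cc3)c2)c1 | intermediate
19 | 2-[2-(4-hydroxy-3-{4-[2-(3-hydroxyphenyl)ethyl]phenoxy}phenyl)ethyl]benzene-1,4-diol | Oc1cccc(CCc2ccc(Oc3cc(CCc4cc(O)ccc4O)ccc3O)cc2)c1 | target

**Step count**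

Total: 9 steps. Longest linear sequence: 8 steps (steps 1–6, 8, 9); step 7 is a one-step side branch.

**Steps most likely to fail**

1. Step 8. The vinylcarbene complex may polymerise or decompose faster than it captures the alkyne, and the terminal alkyne may oligomerise at chromium, so that little phenol forms. The fallback gives up the annulation and brings ring D in as a preformed arene. It sets out from bromide 8, which with PPh3 in toluene at 80 °C should give {4-methoxy-3-{4-[2-(3-methoxyphenyl)ethyl]phenoxy}benzyl}triphenylphosphonium bromide F1. KOtBu in THF converts this into the benzylic ylide F2, which is condensed with 2,5-dimethoxybenzaldehyde to the 2,5-dimethoxystilbene F3 (E/Z mixture). Hydrogenation (H2, Pd/C, EtOAc) gives the tetramethyl ether F4, and BBr3 in CH2Cl2 cleaves all four methyl ethers, so the fallback comes back to the route at target 19.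

2. Step 7. Addition of the Grignard reagent to Cr(CO)6 may be sluggish, and the unsubstituted vinyl complex may polymerise during work-up and concentration. The fallback uses a silyl-stabilised surrogate of the vinyl complex. It sets out from 13: (E)-(2-bromovinyl)trimethylsilane and t-BuLi (2 equiv, Et2O, −78 °C) give (E)-2-(trimethylsilyl)vinyllithium F5, which adds to Cr(CO)6 to give the lithium acylchromate F6. Me3OBF4 converts this into pentacarbonyl{methoxy[(E)-2-(trimethylsilyl)ethenyl]carbene}chromium F7, a complex that should tolerate chromatography and storage. Heating F7 with alkyne 12 in THF at 50 °C is a benzannulation of the same kind, in which the cyclohexadienone intermediate should aromatise by a 1,3-shift of silicon from carbon to oxygen. The product is the tricarbonylchromium complex F8 of the aryl trimethylsilyl ether, which air frees to the aryl trimethylsilyl ether F9. K2CO3 in MeOH removes the silyl group and the fallback comes back to the route at phenol 18.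

3. Step 5. Halogen–lithium exchange and Wurtz-type dimerisation of the electron-rich benzylic bromide, or attack through the allenyl terminus of the anion, may consume the material. The fallback builds the alkyne by homologation instead. It sets out from 8: the lithium enolate of tert-butyl acetate (from LiN(i-Pr)2, THF, −78 °C) should give tert-butyl 3-(4-methoxy-3-{4-[2-(3-methoxyphenyl)ethyl]phenoxy}phenyl)propanoate F10. i-Bu2AlH in CH2Cl2 at −78 °C reduces this to 3-(4-methoxy-3-{4-[2-(3-methoxyphenyl)ethyl]phenoxy}phenyl)propanal F11. Seyferth–Gilbert homologation with dimethyl (1-diazo-2-oxopropyl)phosphonate, K2CO3 and MeOH brings the fallback back to the route at alkyne 12.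

**Further compounds**

F1 | step 8 | {4-methoxy-3-{4-[2-(3-methoxyphenyl)ethyl]phenoxy}benzyl}triphenylphosphonium bromide | COc1cccc(CCc2ccc(Oc3cc(C[P+](c4ccccc4)(c4ccccc4)c4ccccc4)ccc3OC)cc2)c1.[Br-]
F2 | step 8 | (4-methoxy-3-{4-[2-(3-methoxyphenyl)ethyl]phenoxy}benzylidene)triphenylphosphorane | COc1cccc(CCc2ccc(Oc3cc(C=P(c4ccccc4)(c4ccccc4)c4ccccc4)ccc3OC)cc2)c1
F3 | step 8 | 2-[2-(4-methoxy-3-{4-[2-(3-methoxyphenyl)ethyl]phenoxy}phenyl)ethenyl]-1,4-dimethoxybenzene, E/Z mixture | COc1cccc(CCc2ccc(Oc3cc(C=Cc4cc(OC)ccc4OC)ccc3OC)cc2)c1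
F4 | step 8 | 2-[2-(4-methoxy-3-{4-[2-(3-methoxyphenyl)ethyl]phenoxy}phenyl)ethyl]-1,4-dimethoxybenzene | COc1cccc(CCc2ccc(Oc3cc(CCc4cc(OC)ccc4OC)ccc3OC)cc2)c1
F5 | step 7 | (E)-2-(trimethylsilyl)vinyllithium | [Li]/C=C/[Si](C)(C)C
F6 | step 7 | lithium pentacarbonyl[(E)-3-(trimethylsilyl)acryloyl]chromate | C[Si](C)(C)/C=C/C(O[Li])=[Cr](=C=O)(=C=O)(=C=O)(=C=O)=C=O
F7 | step 7 | pentacarbonyl{methoxy[(E)-2-(trimethylsilyl)ethenyl]carbene}chromium | COC(/C=C/[Si](C)(C)C)=[Cr](=C=O)(=C=O)(=C=O)(=C=O)=C=O
F8 | step 7 | tricarbonylchromium complex of F9, Cr(CO)3 η6-bound to ring D, written as two components | COc1ccc(O[Si](C)(C)C)c(CCc2ccc(OC)c(Oc3ccc(CCc4cccc(OC)c4)cc3)c2)c1.O=C=[Cr](=C=O)=C=O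
F9 | step 7 | {4-methoxy-2-[2-(4-methoxy-3-{4-[2-(3-methoxyphenyl)ethyl]phenoxy}phenyl)ethyl]phenoxy}trimethylsilane | COc1ccc(O[Si](C)(C)C)c(CCc2ccc(OC)c(Oc3ccc(CCc4cccc(OC)c4)cc3)c2)c1
F10 | step 5 | tert-butyl 3-(4-methoxy-3-{4-[2-(3-methoxyphenyl)ethyl]phenoxy}phenyl)propanoate | COc1cccc(CCc2ccc(Oc3cc(CCC(=O)OC(C)(C)C)ccc3OC)cc2)c1
F11 | step 5 | 3-(4-methoxy-3-{4-[2-(3-methoxyphenyl)ethyl]phenoxy}phenyl)propanal | COc1cccc(CCc2ccc(Oc3cc(CCC=O)ccc3OC)cc2)c1
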